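**Retrosynthetic overview**

1. The target is reached by global desilylation of its tetrasilyl ether. That ether is cut at the exocyclic ylidene C=C and at the lactone C(=O)–C(α) bond into a C22 polyenynal (ring A half) and a (2Z,4E)-3-iodo-dienyl phenyl carbonate (ring B half).
2. Enabling feature: in the furan-2(5H)-one ring (O1, C2=O, C3, C4, C5) the carbonyl carbon C2 carries only oxygen besides C3, and C3 lies cis to the C5–O1 arm across C3=C4. A (Z)-alkenyl anion at C3 whose O1 already bears C2 as an aryl carbonate therefore closes the ring by 5-exo-trig acyl substitution, and the acidic C5–H2 of the new lactone lets the ylidene be condensed on in the same flask.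
3. The iodo carbonate comes from alkoxide-directed trans-hydroalumination/iodination of an enynol, built by Takai olefination and Sonogashira coupling on the ring B aldehyde. The 5,6-trans-diol of ring B comes from a syn-selective Sharpless epoxidation and a C5-inverting hydrolysis. The polyenynal comes from Sonogashira, Horner–Wadsworth–Emmons and Wittig chain extension.
4. Both carbocycles come from one chiral-pool ketone, (−)-actinol, through a common enol triflate. It supplies the six ring carbons, the three methyl groups and the C3 carbinol stereocentre of each end group.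
5. Ring order: rings A and B are present from the start; the butenolide is the only ring formed, in step 19.

Key step: step 19

Assumption and notation: (4R,6R)-actinol is taken as a commercial chiral building block. End-ring locants C1–C6 follow carotenoid numbering (C1 gem-dimethyl, C3 carbinol, C5 methyl-bearing carbon, C6 chain-bearing carbon). In names, RA = (4R)-4-[(tert-butyldimethylsilyl)oxy]-2,6,6-trimethylcyclohex-1-en-1-yl and RB = (1R,2R,4S)-4-[(tert-butyldimethylsilyl)oxy]-2,6,6-trimethyl-1,2-bis[(triethylsilyl)oxy]cyclohexyl.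

**Route**

Step 1
Reactants: 1 (−)-actinol, (4R,6R)-4-hydroxy-2,2,6-trimethylcyclohexan-1-one
Product: 2 (4R,6R)-4-[(tert-butyldimethylsilyl)oxy]-2,2,6-trimethylcyclohexan-1-one
Conditions: TBSCl, imidazole, DMF, 23 °C
Reagents that add atoms: tert-butyldimethylsilyl chloride, CC(C)(C)[Si](C)(C)Cl
Why: Imidazole-promoted silylation of the only hydroxyl leaves both stereocentres untouched and masks the C3 carbinol for the whole route.

Step 2
Reactants: 2 silyl ether of actinol
Product: 4 (4R)-4-[(tert-butyldimethylsilyl)oxy]-2,6,6-trimethylcyclohex-1-en-1-yl trifluoromethanesulfonate, via lithium enolate 3 (not isolated)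
Conditions: LiN(iPr)2, THF, −78 → 0 °C; then PhNTf2, 0 → 23 °C
Reagents that add atoms: N-phenylbis(trifluoromethanesulfonimide), O=S(=O)(N(c1ccccc1)S(=O)(=O)C(F)(F)F)C(F)(F)F
Why: Enol triflate formation should give one regioisomer because the ketone can enolise only towards the methyl-bearing carbon (the other α-carbon is quaternary), which also removes the superfluous C6 stereocentre of actinol.

Step 3
Reactants: 4 enol triflate; 5 (2E)-3-methylpent-2-en-4-yn-1-ol
Product: 6 (2E)-3-methyl-5-RA-pent-2-en-4-yn-1-ol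
Conditions: Pd(PPh3)4 (5 mol %), CuI (10 mol %), iPr2NH, DMF, 23 °C
Reagents that add atoms: none
Why: Sonogashira coupling of an alkenyl triflate with a terminal alkyne installs the 7,8-didehydro end group and keeps the E geometry of the enynol.

Step 4
Reactants: 6 C15 enynol
Product: 7 (2E)-3-methyl-5-RA-pent-2-en-4-ynal
Conditions: MnO2, CH2Cl2, 23 °C
Reagents that add atoms: none
Why: Allylic oxidation with MnO2 should stop at the enal without isomerising the trisubstituted alkene.

Step 5
Reactants: 7 C15 enynal; 8 triethyl 4-phosphonocrotonate, ethyl (2E)-4-(diethoxyphosphoryl)but-2-enoate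
Product: 9 ethyl (2E,4E,6E)-7-methyl-9-RA-nona-2,4,6-trien-8-ynoate
Conditions: LiCl, DBU, MeCN, 23 °C
Reagents that add atoms: none
Why: Vinylogous Horner–Wadsworth–Emmons olefination under mild LiCl/amidine conditions should be E-selective because the stabilised phosphonate anion adds reversibly.

Step 6
Reactants: 9 C19 trienynoate
Product: 10 (2E,4E,6E)-7-methyl-9-RA-nona-2,4,6-trien-8-yn-1-ol
Conditions: iBu2AlH (2.2 equiv), CH2Cl2, −78 °C
Reagents that add atoms: none
Why: 1,2-Reduction of the conjugated ester by iBu2AlH gives the allylic alcohol without touching the alkyne or the silyl ether.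

Step 7
Reactants: 10 C19 alcohol
Product: 11 (2E,4E,6E)-7-methyl-9-RA-nona-2,4,6-trien-8-ynal
Conditions: MnO2, CH2Cl2, 23 °C, dark
Reagents that add atoms: none
Why: Allylic oxidation with MnO2 is selective for the polyenylic alcohol and is the standard way to polyenals.

Step 8
Reactants: 11 C19 aldehyde; 12 2-(triphenyl-λ5-phosphanylidene)propanal
Product: 13 (2E,4E,6E,8E)-2,9-dimethyl-11-RA-undeca-2,4,6,8-tetraen-10-ynal
Conditions: toluene, 70 °C, dark
Reagents that add atoms: none
Why: Wittig olefination with a stabilised formyl ylide should give the (E)-2-methyl enal and stop after one homologation because the α-branched, more conjugated product aldehyde is less electrophilic.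

Step 9
Reactants: 4 enol triflate
Product: 14 methyl (4R)-4-[(tert-butyldimethylsilyl)oxy]-2,6,6-trimethylcyclohex-1-ene-1-carboxylate
Conditions: Pd(OAc)2 (5 mol %), PPh3 (10 mol %), CO (1 atm), MeOH, Et3N, DMF, 60 °C
Reagents that add atoms: carbon monoxide, [C-]#[O+]; methanol, CO
Why: Palladium-catalysed methoxycarbonylation of the alkenyl triflate (oxidative addition, CO insertion, methanolysis) attaches the future C7 to C6.

Step 10
Reactants: 14 methyl ester
Product: 15 [(4R)-4-[(tert-butyldimethylsilyl)oxy]-2,6,6-trimethylcyclohex-1-en-1-yl]methanol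
Conditions: iBu2AlH (2.2 equiv), CH2Cl2, −78 °C
Reagents that add atoms: none
Why: Reduction of the unsaturated ester by iBu2AlH gives the tetrasubstituted allylic alcohol needed for directed epoxidation.

Step 11
Reactants: 15 allylic alcohol
Product: 16 [(1S,4S,6S)-4-[(tert-butyldimethylsilyl)oxy]-2,2,6-trimethyl-7-oxabicyclo[4.1.0]heptan-1-yl]methanol (oxirane on the ring face that carries the silyloxy group)
Conditions: Ti(OiPr)4 (0.2 equiv), L-(+)-diethyl tartrate (0.24 equiv), t-BuOOH, 4 Å molecular sieves, CH2Cl2, −20 °C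
Reagents that add atoms: tert-butyl hydroperoxide, CC(C)(C)OO
Why: In this Sharpless asymmetric epoxidation the L-(+)-tartrate titanium complex should deliver the peroxide oxygen to the alkene face syn to the C3 silyloxy group, so reagent control sets C5 and C6 as the syn-epoxide.

Step 12
Reactants: 16 syn-epoxy alcohol
Product: 17 (1S,2R,4S)-4-[(tert-butyldimethylsilyl)oxy]-1-(hydroxymethyl)-2,6,6-trimethylcyclohexane-1,2-diol (tertiary hydroxyls trans; C6–OH cis to the C3 silyloxy group)
Conditions: HClO4 (cat.), THF–H2O (4:1), 0 °C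
Reagents that add atoms: water, O
Why: In this acid-catalysed epoxide hydrolysis water should attack the tertiary C5 (C6 is neopentyl and deactivated by the adjacent CH2OH) anti to the oxirane (trans-diaxial opening, Fürst–Plattner rule), which inverts C5, leaves the C6–O bond intact and so sets the (5R,6S) trans-diol.

Step 13
Reactants: 17 triol
Product: 18 tert-butyldimethyl{[(1S,3R,4S)-3,5,5-trimethyl-3,4-bis[(triethylsilyl)oxy]-4-{[(triethylsilyl)oxy]methyl}cyclohexyl]oxy}silane (tris-triethylsilyl ether of 17)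
Conditions: Et3SiOTf (4 equiv), 2,6-lutidine, CH2Cl2, −78 → 23 °C
Reagents that add atoms: triethylsilyl trifluoromethanesulfonate, CC[Si](CC)(CC)OS(=O)(=O)C(F)(F)F
Why: Exhaustive silylation with the silyl triflate caps the primary and the two hindered tertiary hydroxyls, which must not be free during the aluminate and organolithium steps.

Step 14
Reactants: 18 tris-triethylsilyl ether
Product: 19 (1R,2R,4S)-4-[(tert-butyldimethylsilyl)oxy]-2,6,6-trimethyl-1,2-bis[(triethylsilyl)oxy]cyclohexane-1-carbaldehyde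
Conditions: (COCl)2, DMSO, CH2Cl2, −78 → −30 °C; then Et3N, −78 → 0 °C
Reagents that add atoms: none
Why: Swern oxidation applied directly to a primary triethylsilyl ether: the chlorosulfonium ion attacks only the unhindered primary silyl ether oxygen, so the aldehyde forms while the tertiary carbinols stay protected and α-ketol rearrangement is avoided.

Step 15
Reactants: 19 aldehyde
Product: 20 (E)-1-iodo-2-RB-ethene
Conditions: CrCl2 (8 equiv), CHI3 (3 equiv), THF, 0 → 23 °C
Reagents that add atoms: iodoform, IC(I)I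
Why: Takai olefination adds the geminal dichromium species to the aldehyde and eliminates to the (E)-alkenyl iodide, which fixes the E geometry of the C7=C8 bond.

Step 16
Reactants: 20 alkenyl iodide; 21 prop-2-yn-1-ol
Product: 22 (4E)-5-RB-pent-4-en-2-yn-1-ol
Conditions: PdCl2(PPh3)2 (3 mol %), CuI (6 mol %), Et3N, THF, 23 °C
Reagents that add atoms: none
Why: Sonogashira coupling with retention of the alkene geometry gives the conjugated enynol whose three new carbons become C3, C4 and C5 of the furanone.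

Step 17
Reactants: 22 enynol
Product: 24 (2Z,4E)-3-iodo-5-RB-penta-2,4-dien-1-ol, via cyclic vinylalanate 23 (not isolated)
Conditions: NaAlH2(OCH2CH2OMe)2 (Red-Al, 2 equiv), THF, 0 → 23 °C; EtOAc; then I2, −78 → 0 °C
Reagents that add atoms: iodine, II
Why: Alkoxide-directed trans-hydroalumination of the propargylic alcohol places aluminium on the alkyne carbon remote from oxygen in a five-membered alanate, and iodinolysis with retention gives the (2Z)-iodide with iodine cis to the CH2OH arm.

Step 18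
Reactants: 24 iodo dienol
Product: 25 (2Z,4E)-3-iodo-5-RB-penta-2,4-dien-1-yl phenyl carbonate
Conditions: PhOC(O)Cl, pyridine, CH2Cl2, 0 °C
Reagents that add atoms: phenyl chloroformate, O=C(Cl)Oc1ccccc1
Why: Acylation of the primary allylic alcohol gives the mixed aryl carbonate whose carbonyl carbon is the future lactone carbonyl, already bound to the future ring oxygen.

Step 19
Reactants: 25 iodo dienyl phenyl carbonate; 13 C22 polyenynal
Product: 30 (5Z)-3-[(E)-2-RB-ethenyl]-5-[(2E,4E,6E,8E)-2,9-dimethyl-11-RA-undeca-2,4,6,8-tetraen-10-yn-1-ylidene]furan-2(5H)-one, via dienyllithium 26 (not isolated), via butenolide 27 (not isolated), via lithium furanolate 28 (not isolated), via aldol acetate 29 (not isolated)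
Conditions: t-BuLi (2.0 equiv), THF–Et2O, −100 → −78 °C; LiN(SiMe3)2 (1.1 equiv), −78 °C; 13, −78 °C; Ac2O, −78 → 0 °C; DBU, 0 → 23 °C, dark
Reagents that add atoms: none
Why: Iodine–lithium exchange on the alkenyl iodide is faster than addition of t-BuLi to the aryl carbonate at −100 °C and proceeds with retention, so dienyllithium 26 holds its carbanion cis to the CH2–O–C(=O)OPh arm and closes the lactone by 5-exo-trig addition–elimination at the carbonate carbon with loss of phenoxide, the best leaving group on that carbon (Parham-type cyclisation, the closest known type being lactone formation by halogen–lithium exchange next to O-bound carbonates and carbamates). This forms the C2–C3 bond of the furanone and no stereocentre; it needs only the Z-iodide fixed in step 17, and the low temperature together with the internal trap should protect the alkenyllithium from proton transfer. LiN(SiMe3)2 then removes a C5 proton of butenolide 27 to give the aromatic furanolate 28, which should attack polyenal 13 through C5 because C3 is fully substituted and the diene terminus is neopentyl (vinylogous aldol addition). Acetylation of the aldolate and DBU-induced E1cB loss of acetate through the planar furanolate give the ylidene; the Z isomer (chain syn to O1, away from C4–H) is the more stable one and is expected to predominate whatever the configuration of aldol acetate 29. In one flask the step thus closes the only new ring, joins the two halves and completes the C37 chromophore.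

Step 20
Reactants: 30 tetrasilyl ether
Product: 31 CNP0163979.1, (5Z)-3-[(E)-2-[(1R,2R,4S)-1,2,4-trihydroxy-2,6,6-trimethylcyclohexyl]ethenyl]-5-[(2E,4E,6E,8E)-11-[(4R)-4-hydroxy-2,6,6-trimethylcyclohex-1-en-1-yl]-2,9-dimethylundeca-2,4,6,8-tetraen-10-yn-1-ylidene]furan-2(5H)-one
Conditions: HF·pyridine, pyridine, THF, 0 → 23 °C, dark
Reagents that add atoms: none
Why: Fluoride-mediated desilylation under buffered conditions should cleave the two tert-butyldimethylsilyl and two triethylsilyl ethers while sparing the ylidenebutenolide, the polyenyne and the tertiary allylic alcohol.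

**Compound list**

1 | (−)-actinol, (4R,6R)-4-hydroxy-2,2,6-trimethylcyclohexan-1-one | O=C1C(C)(C)C[C@H](O)C[C@H]1C | starting material
2 | (4R,6R)-4-[(tert-butyldimethylsilyl)oxy]-2,2,6-trimethylcyclohexan-1-one | O=C1C(C)(C)C[C@H](O[Si](C)(C)C(C)(C)C)C[C@H]1C | intermediate
3 | lithium (4R)-4-[(tert-butyldimethylsilyl)oxy]-2,6,6-trimethylcyclohex-1-en-1-olate | CC1=C(O[Li])C(C)(C)C[C@H](O[Si](C)(C)C(C)(C)C)C1 | intermediate
4 | (4R)-4-[(tert-butyldimethylsilyl)oxy]-2,6,6-trimethylcyclohex-1-en-1-yl trifluoromethanesulfonate | CC1=C(OS(=O)(=O)C(F)(F)F)C(C)(C)C[C@H](O[Si](C)(C)C(C)(C)C)C1 | intermediate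
5 | (2E)-3-methylpent-2-en-4-yn-1-ol | C#C/C(C)=C/CO | starting material
6 | (2E)-3-methyl-5-RA-pent-2-en-4-yn-1-ol | CC1=C(C#C/C(C)=C/CO)C(C)(C)C[C@H](O[Si](C)(C)C(C)(C)C)C1 | intermediate
7 | (2E)-3-methyl-5-RA-pent-2-en-4-ynal | CC1=C(C#C/C(C)=C/C=O)C(C)(C)C[C@H](O[Si](C)(C)C(C)(C)C)C1 | intermediate
8 | triethyl 4-phosphonocrotonate, ethyl (2E)-4-(diethoxyphosphoryl)but-2-enoate | CCOC(=O)/C=C/CP(=O)(OCC)OCC | starting material
9 | ethyl (2E,4E,6E)-7-methyl-9-RA-nona-2,4,6-trien-8-ynoate | CC1=C(C#C/C(C)=C/C=C/C=C/C(=O)OCC)C(C)(C)C[C@H](O[Si](C)(C)C(C)(C)C)C1 | intermediate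
10 | (2E,4E,6E)-7-methyl-9-RA-nona-2,4,6-trien-8-yn-1-ol | CC1=C(C#C/C(C)=C/C=C/C=C/CO)C(C)(C)C[C@H](O[Si](C)(C)C(C)(C)C)C1 | intermediate
11 | (2E,4E,6E)-7-methyl-9-RA-nona-2,4,6-trien-8-ynal | CC1=C(C#C/C(C)=C/C=C/C=C/C=O)C(C)(C)C[C@H](O[Si](C)(C)C(C)(C)C)C1 | intermediate
12 | 2-(triphenyl-λ5-phosphanylidene)propanal | CC(C=O)=P(c1ccccc1)(c1ccccc1)c1ccccc1 | starting material
13 | (2E,4E,6E,8E)-2,9-dimethyl-11-RA-undeca-2,4,6,8-tetraen-10-ynal | CC1=C(C#C/C(C)=C/C=C/C=C/C=C(C)/C=O)C(C)(C)C[C@H](O[Si](C)(C)C(C)(C)C)C1 | intermediate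
14 | methyl (4R)-4-[(tert-butyldimethylsilyl)oxy]-2,6,6-trimethylcyclohex-1-ene-1-carboxylate | CC1=C(C(=O)OC)C(C)(C)C[C@H](O[Si](C)(C)C(C)(C)C)C1 | intermediate
15 | [(4R)-4-[(tert-butyldimethylsilyl)oxy]-2,6,6-trimethylcyclohex-1-en-1-yl]methanol | CC1=C(CO)C(C)(C)C[C@H](O[Si](C)(C)C(C)(C)C)C1 | intermediate
16 | [(1S,4S,6S)-4-[(tert-butyldimethylsilyl)oxy]-2,2,6-trimethyl-7-oxabicyclo[4.1.0]heptan-1-yl]methanol | OC[C@@]12C(C)(C)C[C@H](O[Si](C)(C)C(C)(C)C)C[C@]1(C)O2 | intermediate
17 | (1S,2R,4S)-4-[(tert-butyldimethylsilyl)oxy]-1-(hydroxymethyl)-2,6,6-trimethylcyclohexane-1,2-diol | OC[C@@]1(O)C(C)(C)C[C@H](O[Si](C)(C)C(C)(C)C)C[C@@]1(C)O | intermediate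
18 | tris-triethylsilyl ether of 17 (primary and both tertiary oxygens silylated) | CC[Si](CC)(CC)OC[C@@]1(O[Si](CC)(CC)CC)C(C)(C)C[C@H](O[Si](C)(C)C(C)(C)C)C[C@@]1(C)O[Si](CC)(CC)CC | intermediate
19 | (1R,2R,4S)-4-[(tert-butyldimethylsilyl)oxy]-2,6,6-trimethyl-1,2-bis[(triethylsilyl)oxy]cyclohexane-1-carbaldehyde | O=C[C@@]1(O[Si](CC)(CC)CC)C(C)(C)C[C@H](O[Si](C)(C)C(C)(C)C)C[C@@]1(C)O[Si](CC)(CC)CC | intermediate
20 | (E)-1-iodo-2-RB-ethene | I/C=C/[C@@]1(O[Si](CC)(CC)CC)C(C)(C)C[C@H](O[Si](C)(C)C(C)(C)C)C[C@@]1(C)O[Si](CC)(CC)CC | intermediate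
21 | prop-2-yn-1-ol | C#CCO | starting material
22 | (4E)-5-RB-pent-4-en-2-yn-1-ol | OCC#C/C=C/[C@@]1(O[Si](CC)(CC)CC)C(C)(C)C[C@H](O[Si](C)(C)C(C)(C)C)C[C@@]1(C)O[Si](CC)(CC)CC | intermediate
23 | sodium 2,2-bis(2-methoxyethoxy)-3-[(E)-2-RB-ethenyl]-2,5-dihydro-1,2-oxaluminol-2-uide (cyclic vinylalanate) | [Na+].COCCO[Al-]1(OCCOC)OCC=C1/C=C/[C@@]2(O[Si](CC)(CC)CC)C(C)(C)C[C@H](O[Si](C)(C)C(C)(C)C)C[C@@]2(C)O[Si](CC)(CC)CC | intermediate
24 | (2Z,4E)-3-iodo-5-RB-penta-2,4-dien-1-ol | OC/C=C(\I)/C=C/[C@@]1(O[Si](CC)(CC)CC)C(C)(C)C[C@H](O[Si](C)(C)C(C)(C)C)C[C@@]1(C)O[Si](CC)(CC)CC | intermediate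
25 | (2Z,4E)-3-iodo-5-RB-penta-2,4-dien-1-yl phenyl carbonate | O=C(Oc1ccccc1)OC/C=C(\I)/C=C/[C@@]2(O[Si](CC)(CC)CC)C(C)(C)C[C@H](O[Si](C)(C)C(C)(C)C)C[C@@]2(C)O[Si](CC)(CC)CC | intermediate
26 | (2E,4E)-3-lithio-5-RB-penta-2,4-dien-1-yl phenyl carbonate | O=C(Oc1ccccc1)OC/C=C(\[Li])/C=C/[C@@]2(O[Si](CC)(CC)CC)C(C)(C)C[C@H](O[Si](C)(C)C(C)(C)C)C[C@@]2(C)O[Si](CC)(CC)CC | intermediate
27 | 3-[(E)-2-RB-ethenyl]furan-2(5H)-one | O=C1OCC=C1/C=C/[C@@]2(O[Si](CC)(CC)CC)C(C)(C)C[C@H](O[Si](C)(C)C(C)(C)C)C[C@@]2(C)O[Si](CC)(CC)CC | intermediate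
28 | lithium 3-[(E)-2-RB-ethenyl]furan-2-olate | [Li]Oc1occc1/C=C/[C@@]2(O[Si](CC)(CC)CC)C(C)(C)C[C@H](O[Si](C)(C)C(C)(C)C)C[C@@]2(C)O[Si](CC)(CC)CC | intermediate
29 | (3E,5E,7E,9E)-3,10-dimethyl-1-{5-oxo-4-[(E)-2-RB-ethenyl]-2,5-dihydrofuran-2-yl}-12-RA-dodeca-3,5,7,9-tetraen-11-yn-2-yl acetate (aldol acetate, mixture of diastereomers at the two new carbinol-derived centres) | CC1=C(C#C/C(C)=C/C=C/C=C/C=C(C)/C(OC(C)=O)C2OC(=O)C(/C=C/[C@@]3(O[Si](CC)(CC)CC)C(C)(C)C[C@H](O[Si](C)(C)C(C)(C)C)C[C@@]3(C)O[Si](CC)(CC)CC)=C2)C(C)(C)C[C@H](O[Si](C)(C)C(C)(C)C)C1 | intermediate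
30 | (5Z)-3-[(E)-2-RB-ethenyl]-5-[(2E,4E,6E,8E)-2,9-dimethyl-11-RA-undeca-2,4,6,8-tetraen-10-yn-1-ylidene]furan-2(5H)-one | CC1=C(C#C/C(C)=C/C=C/C=C/C=C(C)/C=C2C=C(/C=C/[C@@]3(O[Si](CC)(CC)CC)C(C)(C)C[C@H](O[Si](C)(C)C(C)(C)C)C[C@@]3(C)O[Si](CC)(CC)CC)C(=O)O/2)C(C)(C)C[C@H](O[Si](C)(C)C(C)(C)C)C1 | intermediate
31 | CNP0163979.1, (5Z)-3-[(E)-2-[(1R,2R,4S)-1,2,4-trihydroxy-2,6,6-trimethylcyclohexyl]ethenyl]-5-[(2E,4E,6E,8E)-11-[(4R)-4-hydroxy-2,6,6-trimethylcyclohex-1-en-1-yl]-2,9-dimethylundeca-2,4,6,8-tetraen-10-yn-1-ylidene]furan-2(5H)-one | CC1=C(C#C/C(C)=C/C=C/C=C/C=C(C)/C=C2C=C(/C=C/[C@@]3(O)C(C)(C)C[C@H](O)C[C@@]3(C)O)C(=O)O/2)C(C)(C)C[C@H](O)C1 | target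

**Step count and risks**

Total step count: 20. Longest linear sequence: 14 steps (steps 1, 2 and 9–20).

Most likely to fail, step 19. The dienyllithium may be lost by proton transfer, or t-BuLi may attack the carbonate before exchange. Furanolate formation may be incomplete, and the elimination may show poor Z/E control or degrade the polyene; all of this is compounded in one flask. The fallback sets out from 24 and comes back at 30. Carbonylative lactonisation of iodo alcohol 24 [PdCl2(PPh3)2, CO (1 atm), K2CO3, THF, 50 °C] should give butenolide 27, now isolated; in this variant the lactone is closed at the acyl–oxygen bond after CO insertion. Deprotonation to furanolate 28 [LiN(SiMe3)2, THF, −78 °C] and bromination with N-bromosuccinimide should give the 5-bromobutenolide F1. Triphenylphosphine (toluene, 23 °C) should convert it into the phosphonium bromide F2. Wittig reaction of F2 with polyenal 13 (Et3N, CH2Cl2, 0 → 23 °C) should then give 30.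

Second, step 11. The reagent-controlled syn delivery may be mismatched with the ring's own facial bias, and epoxidation of the tetrasubstituted alkene may be sluggish. The fallback sets out from 15 and comes back at 16. Desilylation (Bu4NF, THF) should give the diol F3. Hydroxyl-directed epoxidation [VO(acac)2, t-BuOOH, CH2Cl2, 0 °C], in which the homoallylic ring hydroxyl delivers the oxidant to its own face, should give the syn-epoxy diol F4. Bis-silylation (TBSCl, imidazole, DMF) should give the bis-silyl ether F5, and selective cleavage of the primary silyl ether (HF·pyridine, pyridine, THF, 0 °C) should return 16.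

Third, step 12. Protic acid may cleave the silyl ether, open the oxirane at C6, or trigger a pinacol-type rearrangement of the tertiary cation. The fallback sets out from 16 and comes back at 17. Chelation-directed opening with benzoic acid [Ti(OiPr)4, PhCO2H, CH2Cl2, 23 °C] should deliver benzoate to C5 (the carbon remote from the carbinol) with inversion and give the hydroxy benzoate F6. Methanolysis (K2CO3, MeOH, 0 °C) should then return 17.

**Further compounds**

F1 | step 19 | 5-bromo-3-[(E)-2-RB-ethenyl]furan-2(5H)-one | O=C1OC(Br)C=C1/C=C/[C@@]2(O[Si](CC)(CC)CC)C(C)(C)C[C@H](O[Si](C)(C)C(C)(C)C)C[C@@]2(C)O[Si](CC)(CC)CC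
F2 | step 19 | {5-oxo-4-[(E)-2-RB-ethenyl]-2,5-dihydrofuran-2-yl}triphenylphosphonium bromide | [Br-].O=C1OC([P+](c3ccccc3)(c3ccccc3)c3ccccc3)C=C1/C=C/[C@@]2(O[Si](CC)(CC)CC)C(C)(C)C[C@H](O[Si](C)(C)C(C)(C)C)C[C@@]2(C)O[Si](CC)(CC)CC
F3 | step 11 | (1R)-4-(hydroxymethyl)-3,5,5-trimethylcyclohex-3-en-1-ol | CC1=C(CO)C(C)(C)C[C@H](O)C1
F4 | step 11 | (1S,3S,6S)-6-(hydroxymethyl)-1,5,5-trimethyl-7-oxabicyclo[4.1.0]heptan-3-ol (oxirane syn to the ring hydroxyl) | OC[C@@]12C(C)(C)C[C@H](O)C[C@]1(C)O2
F5 | step 11 | bis(tert-butyldimethylsilyl) ether of F4 | CC(C)(C)[Si](C)(C)OC[C@@]12C(C)(C)C[C@H](O[Si](C)(C)C(C)(C)C)C[C@]1(C)O2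
F6 | step 12 | (1R,2S,5S)-5-[(tert-butyldimethylsilyl)oxy]-2-hydroxy-2-(hydroxymethyl)-1,3,3-trimethylcyclohexyl benzoate | OC[C@@]1(O)C(C)(C)C[C@H](O[Si](C)(C)C(C)(C)C)C[C@@]1(C)OC(=O)c2ccccc2
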